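The route rests on the bond between arene carbon C3, which lies ortho to the phenolic oxygen on C2 of the benzene ring, and the benzylic methine C6 of the heptenoic acid arm. The free ortho-OH is read as the trace of an aromatic Claisen rearrangement. In one operation the (S,E)-pent-3-en-2-yl ether of 2'-hydroxy-5'-methoxyacetophenone forms this C–C bond at the only open ortho carbon and relays its easily set C–O stereocentre into the (R)-benzylic centre. The propenyl group is then trimmed by ethenolysis and extended by hydroformylation–Wittig olefination. The trienoyl arm is grown last from the acetyl group by Claisen–Schmidt condensation.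

Key step: step 3

Remark: the benzylic stereocentre of the target is (R) and all four chain double bonds are E; (E)-pent-3-en-2-one, 1-(2-hydroxy-5-methoxyphenyl)ethan-1-one and (E)-4,4-dimethoxybut-2-enal are taken as the commercial materials.

Step 1
Reactants: 1 (E)-pent-3-en-2-one
Product: 2 (2R,3E)-pent-3-en-2-ol
Conditions: (S)-Me-CBS (10 mol%), catecholborane (1.5 equiv), toluene, −78 °C; MeOH quench
Reagents that add atoms: none
Why: Corey–Bakshi–Shibata reduction, in which the (S)-oxazaborolidine binds the enone with the propenyl group as the large substituent and delivers hydride 1,2 to set the (R)-carbinol centre, while catecholborane at −78 °C leaves the C=C bond untouched.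

Step 2
Reactants: 2 (2R,3E)-pent-3-en-2-ol; 3 1-(2-hydroxy-5-methoxyphenyl)ethan-1-one
Product: 4 1-[5-methoxy-2-{[(2S,3E)-pent-3-en-2-yl]oxy}phenyl]ethan-1-one
Conditions: PPh3, DIAD, THF, 0 °C → rt
Reagents that add atoms: none
Why: Mitsunobu etherification, in which the acidic phenol displaces the oxyphosphonium ion by SN2 with inversion to set the (S)-C–O centre, and because the 1,3-dimethylallyl unit is symmetric an SN2′ leak cannot give a constitutional isomer.

Step 3
Reactants: 4 1-[5-methoxy-2-{[(2S,3E)-pent-3-en-2-yl]oxy}phenyl]ethan-1-one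
Product: 6 1-{2-hydroxy-5-methoxy-3-[(2R,3E)-pent-3-en-2-yl]phenyl}ethan-1-one, via dienone 5 (not isolated)
Conditions: Eu(fod)3 (10 mol%), CHCl3, 50 °C
Reagents that add atoms: none
Why: Eu(III), held between the acetyl and ether oxygens, polarises the O–C bond, and a concerted suprafacial [3,3]-sigmatropic shift through a chair transition state joins the methyl-bearing alkene terminus to the free ortho carbon C3, giving dienone 5, which tautomerises at once to phenol 6. The closest known reaction type is the Lewis-acid-catalysed aromatic Claisen rearrangement of α,γ-dimethylallyl aryl ethers with 1,3-chirality transfer. No ring is closed; only the six-membered transition state is cyclic. The new benzylic stereocentre is controlled by the (S)-C–O centre of 4 together with the E-geometry of the alkene: with the carbinol methyl pseudo-equatorial, the new bond forms on the allyl face from which oxygen departs, which gives (R) and an (E)-alkene. The step needs ortho-regioselectivity and chair selectivity; the acetyl group blocks the second ortho carbon and the methoxy group the para carbon, so only the C3 adduct can rearomatise, and the mild catalysed conditions disfavour ionisation, the axial-methyl chair and the abnormal Claisen pathway.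

Step 4
Reactants: 6 1-{2-hydroxy-5-methoxy-3-[(2R,3E)-pent-3-en-2-yl]phenyl}ethan-1-one
Product: 7 1-{3-[(2R)-but-3-en-2-yl]-2-hydroxy-5-methoxyphenyl}ethan-1-one
Conditions: ethylene (5 bar), Hoveyda–Grubbs II (5 mol%), 1,4-benzoquinone (10 mol%), CH2Cl2, 40 °C
Reagents that add atoms: ethylene, C=C
Why: Ethenolysis (olefin cross-metathesis with ethylene), in which excess ethylene and loss of volatile propene drive the 1,2-disubstituted alkene to the terminal vinyl group without touching the benzylic centre, with benzoquinone suppressing Ru–H double-bond migration.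

Step 5
Reactants: 7 1-{3-[(2R)-but-3-en-2-yl]-2-hydroxy-5-methoxyphenyl}ethan-1-one
Product: 9 ethyl (2E,6R)-6-(3-acetyl-2-hydroxy-5-methoxyphenyl)hept-2-enoate, via aldehyde 8 (not isolated)
Conditions: Rh(acac)(CO)2 (1 mol%), Xantphos (3 mol%), CO/H2 (1:1, 10 bar), toluene, 70 °C; vent; then Ph3P=CHCO2Et (1.5 equiv), rt
Reagents that add atoms: carbon monoxide, [C-]#[O+]; ethyl (triphenylphosphoranylidene)acetate, CCOC(=O)C=P(c1ccccc1)(c1ccccc1)c1ccccc1
Why: Tandem linear-selective Rh/Xantphos hydroformylation (the α-branch at the allylic centre and the wide-bite-angle ligand both favour the n-aldehyde) and Wittig olefination with a stabilised ylide, which is E-selective and takes the aldehyde but not the aryl ketone.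

Step 6
Reactants: 10 (2E)-4,4-dimethoxybut-2-enal
Product: 12 ethyl (2E,4E)-6-oxohexa-2,4-dienoate, via acetal ester 11 (not isolated)
Conditions: Ph3P=CHCO2Et, CH2Cl2, rt; then 1 M HCl, THF, rt
Reagents that add atoms: ethyl (triphenylphosphoranylidene)acetate, CCOC(=O)C=P(c1ccccc1)(c1ccccc1)c1ccccc1; water, O
Why: Wittig olefination with the stabilised ylide should give the (E)-enoate, and mild aqueous acid then unmasks the dimethyl acetal to the conjugated aldehyde.

Step 7
Reactants: 9 ethyl (2E,6R)-6-(3-acetyl-2-hydroxy-5-methoxyphenyl)hept-2-enoate; 12 ethyl (2E,4E)-6-oxohexa-2,4-dienoate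
Product: 15 (2E,4E,6E)-8-{3-[(2R,5E)-6-carboxyhex-5-en-2-yl]-2-hydroxy-5-methoxyphenyl}-8-oxoocta-2,4,6-trienoic acid (target), via aldol adduct 13 (not isolated), via diester trienone 14 (not isolated)
Conditions: NaOEt (3 equiv), EtOH, 0 °C → rt, Ar, dark; then 2 M aq. NaOH, rt; then 1 M HCl, 0 °C
Reagents that add atoms: sodium hydroxide, [Na+].[OH-]
Why: Claisen–Schmidt aldol condensation of the methyl ketone with the non-enolisable dienal followed by E1cB dehydration should give the (E)-trienone, ethoxide in ethanol leaving the ethyl esters unchanged during C–C bond formation, after which hydroxide saponifies both esters while the ortho-phenoxide keeps the hydroxyaryl enone in its open form.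

Compound list
1 | (E)-pent-3-en-2-one | C/C=C/C(C)=O | starting material
2 | (2R,3E)-pent-3-en-2-ol | C/C=C/[C@@H](C)O | intermediate
3 | 1-(2-hydroxy-5-methoxyphenyl)ethan-1-one (2'-hydroxy-5'-methoxyacetophenone) | COc1ccc(O)c(C(C)=O)c1 | starting material
4 | 1-[5-methoxy-2-{[(2S,3E)-pent-3-en-2-yl]oxy}phenyl]ethan-1-one | C/C=C/[C@H](C)Oc1ccc(OC)cc1C(C)=O | intermediate
5 | (6R)-2-acetyl-4-methoxy-6-[(2R,3E)-pent-3-en-2-yl]cyclohexa-2,4-dien-1-one | O=C1C(C(C)=O)=CC(OC)=C[C@H]1[C@H](C)/C=C/C | intermediate
6 | 1-{2-hydroxy-5-methoxy-3-[(2R,3E)-pent-3-en-2-yl]phenyl}ethan-1-one | C/C=C/[C@@H](C)c1cc(OC)cc(C(C)=O)c1O | intermediate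
7 | 1-{3-[(2R)-but-3-en-2-yl]-2-hydroxy-5-methoxyphenyl}ethan-1-one | C=C[C@@H](C)c1cc(OC)cc(C(C)=O)c1O | intermediate
8 | (4R)-4-(3-acetyl-2-hydroxy-5-methoxyphenyl)pentanal | O=CCC[C@@H](C)c1cc(OC)cc(C(C)=O)c1O | intermediate
9 | ethyl (2E,6R)-6-(3-acetyl-2-hydroxy-5-methoxyphenyl)hept-2-enoate | CCOC(=O)/C=C/CC[C@@H](C)c1cc(OC)cc(C(C)=O)c1O | intermediate
10 | (2E)-4,4-dimethoxybut-2-enal (fumaraldehyde mono(dimethyl acetal)) | COC(OC)/C=C/C=O | starting material
11 | ethyl (2E,4E)-6,6-dimethoxyhexa-2,4-dienoate | CCOC(=O)/C=C/C=C/C(OC)OC | intermediate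
12 | ethyl (2E,4E)-6-oxohexa-2,4-dienoate | CCOC(=O)/C=C/C=C/C=O | intermediate
13 | ethyl (2E,4E)-8-{3-[(2R,5E)-7-ethoxy-7-oxohept-5-en-2-yl]-2-hydroxy-5-methoxyphenyl}-6-hydroxy-8-oxoocta-2,4-dienoate (both C6 epimers) | CCOC(=O)/C=C/C=C/C(O)CC(=O)c1cc(OC)cc([C@H](C)CC/C=C/C(=O)OCC)c1O | intermediate
14 | ethyl (2E,4E,6E)-8-{3-[(2R,5E)-7-ethoxy-7-oxohept-5-en-2-yl]-2-hydroxy-5-methoxyphenyl}-8-oxoocta-2,4,6-trienoate | CCOC(=O)/C=C/C=C/C=C/C(=O)c1cc(OC)cc([C@H](C)CC/C=C/C(=O)OCC)c1O | intermediate
15 | (2E,4E,6E)-8-{3-[(2R,5E)-6-carboxyhex-5-en-2-yl]-2-hydroxy-5-methoxyphenyl}-8-oxoocta-2,4,6-trienoic acid | COc1cc(C(=O)/C=C/C=C/C=C/C(=O)O)c(O)c([C@H](C)CC/C=C/C(=O)O)c1 | target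

Total step count: 7. Longest linear sequence: 6 steps (steps 1, 2, 3, 4, 5, 7); step 6 is a one-step side branch.

Steps most likely to fail

Step 3. The transfer of chirality may be eroded by Lewis-acid-induced ionisation of the ether to a 1,3-dimethylallyl cation and recombination. It may also leak through the chair with an axial methyl group to the (Z)-alkene, which carries the opposite benzylic configuration and would be merged into the wrong enantiomer by the ethenolysis. The catalyst may in addition be sequestered by the chelating hydroxy-ketone product. The fallback forms the same aryl–C bond intermolecularly by copper-catalysed enantioselective SN2′ allylic arylation. It sets out from 3: ortho-bromination (NBS, cat. i-Pr2NH, CH2Cl2) should give 1-(3-bromo-2-hydroxy-5-methoxyphenyl)ethan-1-one F1, and MOMCl/i-Pr2NEt then 1-[3-bromo-5-methoxy-2-(methoxymethoxy)phenyl]ethan-1-one F2. Miyaura borylation with bis(neopentyl glycolato)diboron (Pd(dppf)Cl2, KOAc, dioxane, 80 °C) should give 1-[3-(5,5-dimethyl-1,3,2-dioxaborinan-2-yl)-5-methoxy-2-(methoxymethoxy)phenyl]ethan-1-one F3. Coupling with (E)-but-2-en-1-yl diethyl phosphate under CuCl/chiral NHC catalysis (NaOMe, THF, 30 °C; ligand enantiomer chosen for the (R)-branched product) should give 1-{3-[(2R)-but-3-en-2-yl]-5-methoxy-2-(methoxymethoxy)phenyl}ethan-1-one F4. Removal of the MOM group (HCl, MeOH, rt) brings the sequence back to the route at 7.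

Step 5. Rh–H-mediated migration of the double bond into conjugation with the arene would erase the stereocentre; the branched aldehyde may also form, or the aldehyde may be trapped by the neighbouring phenol. The fallback sets out from 7 and replaces carbonylation by a boron-based C–C coupling. Ir-catalysed anti-Markovnikov hydroboration ([Ir(cod)Cl]2/dppm, HBpin, CH2Cl2, rt; the transient phenol O–B bond is hydrolysed on work-up) should give 1-{2-hydroxy-5-methoxy-3-[(2R)-4-(4,4,5,5-tetramethyl-1,3,2-dioxaborolan-2-yl)butan-2-yl]phenyl}ethan-1-one F5. B-alkyl Suzuki–Miyaura coupling of F5 with ethyl (E)-3-iodoacrylate (Pd(dppf)Cl2, K3PO4, THF/H2O, 60 °C) returns to the route at 9.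

Step 7. The polyenal may decompose under alkoxide or hydroxide (conjugate addition, oligomerisation), a second enolate may add to the trienone, and during saponification retro-aldol cleavage or oxa-Michael closure to a chroman-4-one may intervene. The fallback sets out from 9 and 12 and separates the three events under non-equilibrating, non-hydroxide conditions. A directed aldol addition of the phenoxide–enolate dianion (LiHMDS 2.2 equiv, THF, −78 °C, then 12) should give aldol adduct 13, now isolated. Acid-catalysed dehydration (p-TsOH cat., toluene, 40 °C) should give diester 14, also isolated. Neutral ester cleavage with Me3SnOH (1,2-dichloroethane, 70 °C) returns to the route at 15. No compound outside the list is made (F0).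

Further compounds
F1 | step 3 | 1-(3-bromo-2-hydroxy-5-methoxyphenyl)ethan-1-one | CC(=O)c1cc(OC)cc(Br)c1O
F2 | step 3 | 1-[3-bromo-5-methoxy-2-(methoxymethoxy)phenyl]ethan-1-one | CC(=O)c1cc(OC)cc(Br)c1OCOC
F3 | step 3 | 1-[3-(5,5-dimethyl-1,3,2-dioxaborinan-2-yl)-5-methoxy-2-(methoxymethoxy)phenyl]ethan-1-one | CC(=O)c1cc(OC)cc(B2OCC(C)(C)CO2)c1OCOC
F4 | step 3 | 1-{3-[(2R)-but-3-en-2-yl]-5-methoxy-2-(methoxymethoxy)phenyl}ethan-1-one | C=C[C@@H](C)c1cc(OC)cc(C(C)=O)c1OCOC
F5 | step 5 | 1-{2-hydroxy-5-methoxy-3-[(2R)-4-(4,4,5,5-tetramethyl-1,3,2-dioxaborolan-2-yl)butan-2-yl]phenyl}ethan-1-one | CC(=O)c1cc(OC)cc([C@H](C)CCB2OC(C)(C)C(C)(C)O2)c1O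
F0 | step 7 | none | none
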